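## Retrosynthetic overview

1. Numbering: C1 = CO2H, dioxane carbons C3–C6, carbinol C9. The 1,2-dioxane is closed last at C6–O by 6-endo cycloperoxymercuration of an (E)-alkenyl β-hydroperoxy acid; the C3 centre sets quaternary C6.
2. Key step: the C3–OO bond is made in an electrolysis. Cathodically generated superoxide opens a trans-β-lactone at its alkyl C–O carbon with inversion.
3. β-Lactone ⇐ CO insertion into a terminal epoxide, then trans-methylation (C2). Epoxide ⇐ (R)-epichlorohydrin + (E)-alkenylalanate (C4–C5 bond) from carboalumination of a terminal alkyne.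
4. Alkyne (C9 carbinol, exo-methylene, cyclohexenyl unit) ⇐ (R)-5-oxotetrahydrofuran-2-carboxylic acid: Grignard acylation (C10–C11), methylenation, lactol/Seyferth–Gilbert homologation.
5. Ring order: cyclohexene and γ-lactone are bought; the γ-lactone is opened, an oxetan-2-one is built and opened, and the 1,2-dioxane is formed last.

Assumption: β-homocyclocitral, (R)-5-oxotetrahydrofuran-2-carboxylic acid (made from D-glutamic acid) and (R)-epichlorohydrin are bought as such.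

## Route

Step 1
Reactants: 1 2-(2,6,6-trimethylcyclohex-1-en-1-yl)acetaldehyde (β-homocyclocitral)
Product: 2 2-(2,6,6-trimethylcyclohex-1-en-1-yl)ethan-1-ol
Conditions: NaBH4, MeOH, 0 °C
Reagents that add atoms: none
Why: Borohydride reduction of the aldehyde to the primary alcohol; the tetrasubstituted alkene is inert and no stereocentre is involved.

Step 2
Reactants: 2 2-(2,6,6-trimethylcyclohex-1-en-1-yl)ethan-1-ol
Product: 3 2-(2-bromoethyl)-1,3,3-trimethylcyclohex-1-ene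
Conditions: CBr4, PPh3, CH2Cl2, 0 °C
Reagents that add atoms: carbon tetrabromide BrC(Br)(Br)Br
Why: Appel reaction converts the primary alcohol into the bromide under neutral conditions that leave the alkene alone.

Step 3
Reactants: 4 (R)-5-oxotetrahydrofuran-2-carboxylic acid
Product: 5 (R)-5-oxotetrahydrofuran-2-carbonyl chloride
Conditions: (COCl)2, DMF (cat.), CH2Cl2, 0 °C → rt
Reagents that add atoms: oxalyl chloride ClC(=O)C(=O)Cl
Why: Acid chloride formation through the Vilsmeier intermediate; the bought C–O stereocentre (target C9) is not touched.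

Step 4
Reactants: 3 2-(2-bromoethyl)-1,3,3-trimethylcyclohex-1-ene; 5 (R)-5-oxotetrahydrofuran-2-carbonyl chloride
Product: 7 (5R)-5-[3-(2,6,6-trimethylcyclohex-1-en-1-yl)propanoyl]dihydrofuran-2(3H)-one, via alkylmagnesium bromide 6 (not isolated)
Conditions: Mg, THF, rt; then CuI (5 mol %), 5, THF, −78 °C
Reagents that add atoms: none
Why: Copper-catalysed acylation of the Grignard reagent by the acid chloride stops at the ketone at −78 °C and spares the lactone, and the α-oxygenated stereocentre is not enolised.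

Step 5
Reactants: 7 (5R)-5-[3-(2,6,6-trimethylcyclohex-1-en-1-yl)propanoyl]dihydrofuran-2(3H)-one
Product: 8 (5R)-5-[4-(2,6,6-trimethylcyclohex-1-en-1-yl)but-1-en-2-yl]dihydrofuran-2(3H)-one
Conditions: Zn, CH2Br2, TiCl4, THF, 0 °C → rt
Reagents that add atoms: dibromomethane BrCBr
Why: Takai–Lombardo methylenation is non-basic and selective for the ketone over the lactone, so the adjacent stereocentre is not epimerised.

Step 6
Reactants: 8 (5R)-5-[4-(2,6,6-trimethylcyclohex-1-en-1-yl)but-1-en-2-yl]dihydrofuran-2(3H)-one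
Product: 10 (3R)-2-[2-(2,6,6-trimethylcyclohex-1-en-1-yl)ethyl]hept-1-en-6-yn-3-ol, via lactol 9 (not isolated)
Conditions: i-Bu2AlH, CH2Cl2, −78 °C; then MeOH, K2CO3, dimethyl (1-diazo-2-oxopropyl)phosphonate, −78 °C → rt
Reagents that add atoms: dimethyl (1-diazo-2-oxopropyl)phosphonate CC(=O)C(=[N+]=[N-])P(=O)(OC)OC
Why: Partial reduction of the lactone to the lactol and Seyferth–Gilbert homologation with the Ohira–Bestmann reagent turn the lactone carbon into a terminal alkyne and free the stereocentre as the secondary alcohol without breaking its C–O bond.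

Step 7
Reactants: 10 (3R)-2-[2-(2,6,6-trimethylcyclohex-1-en-1-yl)ethyl]hept-1-en-6-yn-3-ol
Product: 11 tert-butyldimethyl{[(3R)-2-[2-(2,6,6-trimethylcyclohex-1-en-1-yl)ethyl]hept-1-en-6-yn-3-yl]oxy}silane
Conditions: TBSCl, imidazole, DMF, rt
Reagents that add atoms: tert-butyldimethylsilyl chloride CC(C)(C)[Si](C)(C)Cl
Why: Silylation masks the C9 hydroxyl, which would otherwise close a tetrahydrofuran onto C6 in step 12 (silyl ether protection).

Step 8
Reactants: 11 tert-butyldimethyl{[(3R)-2-[2-(2,6,6-trimethylcyclohex-1-en-1-yl)ethyl]hept-1-en-6-yn-3-yl]oxy}silane; 12 (R)-epichlorohydrin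
Product: 16 (2R)-2-[(2E,6R)-6-(tert-butyldimethylsilyloxy)-3-methyl-7-methylidene-9-(2,6,6-trimethylcyclohex-1-en-1-yl)non-2-en-1-yl]oxirane, via alkenylalane 13 (not isolated), via lithium alanate 14 (not isolated), via chlorohydrin 15 (not isolated)
Conditions: AlMe3 (2 equiv), Cp2ZrCl2 (20 mol %), CH2Cl2, 0 °C → rt; volatiles removed; n-BuLi, hexane–THF, −78 °C; 12, −78 → 0 °C; then NaOH, MeOH–H2O, rt
Reagents that add atoms: trimethylaluminium C[Al](C)C
Why: Negishi zirconium-catalysed syn-carboalumination puts methyl on the internal alkyne carbon and gives only the (E)-alkenylalane, whose butyl ate complex opens the epoxide of 12 at CH2 (not at C–Cl) so that the bought stereocentre is carried over untouched, and base then closes the chlorohydrin to the terminal epoxide (Williamson-type ring closure).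

Step 9
Reactants: 16 (2R)-2-[(2E,6R)-6-(tert-butyldimethylsilyloxy)-3-methyl-7-methylidene-9-(2,6,6-trimethylcyclohex-1-en-1-yl)non-2-en-1-yl]oxirane
Product: 17 (4R)-4-[(2E,6R)-6-(tert-butyldimethylsilyloxy)-3-methyl-7-methylidene-9-(2,6,6-trimethylcyclohex-1-en-1-yl)non-2-en-1-yl]oxetan-2-one
Conditions: CO (60 bar), [(salph)Al(THF)2][Co(CO)4] (2 mol %), DME, 50 °C
Reagents that add atoms: carbon monoxide [C-]#[O+]
Why: Ring-expanding carbonylation of the epoxide (Lewis acid activation, SN2 attack of Co(CO)4− at the unsubstituted carbon, CO insertion, ring closure) gives the 4-substituted β-lactone with retention at the substituted C–O carbon.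

Step 10
Reactants: 17 (4R)-4-[(2E,6R)-6-(tert-butyldimethylsilyloxy)-3-methyl-7-methylidene-9-(2,6,6-trimethylcyclohex-1-en-1-yl)non-2-en-1-yl]oxetan-2-one
Product: 18 (3R,4R)-3-methyl-4-[(2E,6R)-6-(tert-butyldimethylsilyloxy)-3-methyl-7-methylidene-9-(2,6,6-trimethylcyclohex-1-en-1-yl)non-2-en-1-yl]oxetan-2-one
Conditions: LiN(i-Pr)2 (1.1 equiv), THF, −78 °C; MeI, −78 °C
Reagents that add atoms: iodomethane CI
Why: Alkylation of the β-lactone enolate takes place on the face opposite the C4 side chain of the flat four-membered ring, so the new methyl stereocentre (target C2) is set trans by the epichlorohydrin-derived centre (substrate-controlled enolate alkylation).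

Step 11
Reactants: 18 (3R,4R)-3-methyl-4-[(2E,6R)-6-(tert-butyldimethylsilyloxy)-3-methyl-7-methylidene-9-(2,6,6-trimethylcyclohex-1-en-1-yl)non-2-en-1-yl]oxetan-2-one
Product: 19 (2R,3S,5E,9R)-9-(tert-butyldimethylsilyloxy)-3-hydroperoxy-2,6-dimethyl-10-methylidene-12-(2,6,6-trimethylcyclohex-1-en-1-yl)dodec-5-enoic acid
Conditions: O2 (1 atm), Bu4NBF4, DMF, −30 °C, divided cell, carbon-felt cathode at −1.0 V vs Ag/AgCl, Zn anode, 18 added slowly; then aq. H3PO4, 0 °C
Reagents that add atoms: dioxygen O=O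
Why: Proposed new method: cathodic reduction of O2 gives tetrabutylammonium superoxide, a weakly basic but strongly nucleophilic oxygen anion (conjugate acid pKa about 4.8, like a carboxylate), which should attack the β-lactone at C4 by SN2 with alkyl–oxygen fission and inversion (setting target C3), the peroxyl radical formed being reduced at once by a second superoxide to the peroxide anion that is protonated on work-up; the closest known reaction types are the SN2 displacement of secondary alkyl halides and sulfonates by electrogenerated superoxide and the SN2 ring opening of β-lactones at C4 by carboxylate or azide.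

Step 12
Reactants: 19 (2R,3S,5E,9R)-9-(tert-butyldimethylsilyloxy)-3-hydroperoxy-2,6-dimethyl-10-methylidene-12-(2,6,6-trimethylcyclohex-1-en-1-yl)dodec-5-enoic acid
Product: 21 (2R)-2-[(3S,6S)-6-[(3R)-3-(tert-butyldimethylsilyloxy)-4-methylidene-6-(2,6,6-trimethylcyclohex-1-en-1-yl)hexyl]-6-methyl-1,2-dioxan-3-yl]propanoic acid, via organomercurial 20 (not isolated)
Conditions: Hg(OAc)2 (1.05 equiv), CH2Cl2, 0 °C; then NaBH4, aq. NaOH, 0 °C
Reagents that add atoms: none
Why: Cycloperoxymercuration–demercuration: the mercurinium ion of the trisubstituted alkene is opened anti by the hydroperoxide at the tertiary carbon (Markovnikov 6-endo closure), and because the (E)-geometry forces the C7 chain equatorial and the methyl axial while the C3 substituent sits equatorial in the chair transition state, quaternary C6 is set by C3 before NaBH4 replaces mercury by hydrogen.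

Step 13
Reactants: 21 (2R)-2-[(3S,6S)-6-[(3R)-3-(tert-butyldimethylsilyloxy)-4-methylidene-6-(2,6,6-trimethylcyclohex-1-en-1-yl)hexyl]-6-methyl-1,2-dioxan-3-yl]propanoic acid
Product: 22 (2R)-2-[(3S,6R)-6-[(3R)-3-hydroxy-4-methylidene-6-(2,6,6-trimethylcyclohex-1-en-1-yl)hexyl]-6-methyl-1,2-dioxan-3-yl]propanoic acid (CNP0205216.4)
Conditions: HF·pyridine, THF, 0 °C → rt
Reagents that add atoms: none
Why: Fluoride-induced cleavage of the silyl ether under mildly acidic conditions frees the allylic alcohol without touching the dialkyl peroxide, the acid or the alkenes (desilylation).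

## Compound list

1 | 2-(2,6,6-trimethylcyclohex-1-en-1-yl)acetaldehyde | O=CCC1=C(C)CCCC1(C)C | starting material
2 | 2-(2,6,6-trimethylcyclohex-1-en-1-yl)ethan-1-ol | OCCC1=C(C)CCCC1(C)C | intermediate
3 | 2-(2-bromoethyl)-1,3,3-trimethylcyclohex-1-ene | BrCCC1=C(C)CCCC1(C)C | intermediate
4 | (R)-5-oxotetrahydrofuran-2-carboxylic acid | OC(=O)[C@H]1CCC(=O)O1 | starting material
5 | (R)-5-oxotetrahydrofuran-2-carbonyl chloride | ClC(=O)[C@H]1CCC(=O)O1 | intermediate
6 | [2-(2,6,6-trimethylcyclohex-1-en-1-yl)ethyl]magnesium bromide | Br[Mg]CCC1=C(C)CCCC1(C)C | intermediate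
7 | (5R)-5-[3-(2,6,6-trimethylcyclohex-1-en-1-yl)propanoyl]dihydrofuran-2(3H)-one | O=C(CCC1=C(C)CCCC1(C)C)[C@H]1CCC(=O)O1 | intermediate
8 | (5R)-5-[4-(2,6,6-trimethylcyclohex-1-en-1-yl)but-1-en-2-yl]dihydrofuran-2(3H)-one | C=C(CCC1=C(C)CCCC1(C)C)[C@H]1CCC(=O)O1 | intermediate
9 | (5R)-5-[4-(2,6,6-trimethylcyclohex-1-en-1-yl)but-1-en-2-yl]tetrahydrofuran-2-ol (lactol, both anomers) | C=C(CCC1=C(C)CCCC1(C)C)[C@H]1CCC(O)O1 | intermediate
10 | (3R)-2-[2-(2,6,6-trimethylcyclohex-1-en-1-yl)ethyl]hept-1-en-6-yn-3-ol | C=C(CCC1=C(C)CCCC1(C)C)[C@H](O)CCC#C | intermediate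
11 | tert-butyldimethyl{[(3R)-2-[2-(2,6,6-trimethylcyclohex-1-en-1-yl)ethyl]hept-1-en-6-yn-3-yl]oxy}silane | C=C(CCC1=C(C)CCCC1(C)C)[C@H](O[Si](C)(C)C(C)(C)C)CCC#C | intermediate
12 | (R)-epichlorohydrin, (2R)-2-(chloromethyl)oxirane | ClC[C@H]1CO1 | starting material
13 | dimethyl[(1E,5R)-5-(tert-butyldimethylsilyloxy)-2-methyl-6-methylidene-8-(2,6,6-trimethylcyclohex-1-en-1-yl)oct-1-en-1-yl]alumane | C=C(CCC1=C(C)CCCC1(C)C)[C@H](O[Si](C)(C)C(C)(C)C)CC/C(C)=C/[Al](C)C | intermediate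
14 | lithium butyldimethyl[(1E,5R)-5-(tert-butyldimethylsilyloxy)-2-methyl-6-methylidene-8-(2,6,6-trimethylcyclohex-1-en-1-yl)oct-1-en-1-yl]aluminate | C=C(CCC1=C(C)CCCC1(C)C)[C@H](O[Si](C)(C)C(C)(C)C)CC/C(C)=C/[Al-](C)(C)CCCC.[Li+] | intermediate
15 | (2R,4E,8R)-8-(tert-butyldimethylsilyloxy)-1-chloro-5-methyl-9-methylidene-11-(2,6,6-trimethylcyclohex-1-en-1-yl)undec-4-en-2-ol | C=C(CCC1=C(C)CCCC1(C)C)[C@H](O[Si](C)(C)C(C)(C)C)CC/C(C)=C/C[C@@H](O)CCl | intermediate
16 | (2R)-2-[(2E,6R)-6-(tert-butyldimethylsilyloxy)-3-methyl-7-methylidene-9-(2,6,6-trimethylcyclohex-1-en-1-yl)non-2-en-1-yl]oxirane | C=C(CCC1=C(C)CCCC1(C)C)[C@H](O[Si](C)(C)C(C)(C)C)CC/C(C)=C/C[C@@H]1CO1 | intermediate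
17 | (4R)-4-[(2E,6R)-6-(tert-butyldimethylsilyloxy)-3-methyl-7-methylidene-9-(2,6,6-trimethylcyclohex-1-en-1-yl)non-2-en-1-yl]oxetan-2-one | C=C(CCC1=C(C)CCCC1(C)C)[C@H](O[Si](C)(C)C(C)(C)C)CC/C(C)=C/C[C@@H]1CC(=O)O1 | intermediate
18 | (3R,4R)-3-methyl-4-[(2E,6R)-6-(tert-butyldimethylsilyloxy)-3-methyl-7-methylidene-9-(2,6,6-trimethylcyclohex-1-en-1-yl)non-2-en-1-yl]oxetan-2-one | C=C(CCC1=C(C)CCCC1(C)C)[C@H](O[Si](C)(C)C(C)(C)C)CC/C(C)=C/C[C@@H]1[C@@H](C)C(=O)O1 | intermediate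
19 | (2R,3S,5E,9R)-9-(tert-butyldimethylsilyloxy)-3-hydroperoxy-2,6-dimethyl-10-methylidene-12-(2,6,6-trimethylcyclohex-1-en-1-yl)dodec-5-enoic acid | C=C(CCC1=C(C)CCCC1(C)C)[C@H](O[Si](C)(C)C(C)(C)C)CC/C(C)=C/C[C@H](OO)[C@@H](C)C(=O)O | intermediate
20 | (2R)-2-[(3S,5S,6R)-5-(acetoxymercurio)-6-[(3R)-3-(tert-butyldimethylsilyloxy)-4-methylidene-6-(2,6,6-trimethylcyclohex-1-en-1-yl)hexyl]-6-methyl-1,2-dioxan-3-yl]propanoic acid | C=C(CCC1=C(C)CCCC1(C)C)[C@H](O[Si](C)(C)C(C)(C)C)CC[C@]1(C)[C@@H]([Hg]OC(C)=O)C[C@@H]([C@@H](C)C(=O)O)OO1 | intermediate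
21 | (2R)-2-[(3S,6S)-6-[(3R)-3-(tert-butyldimethylsilyloxy)-4-methylidene-6-(2,6,6-trimethylcyclohex-1-en-1-yl)hexyl]-6-methyl-1,2-dioxan-3-yl]propanoic acid | C=C(CCC1=C(C)CCCC1(C)C)[C@H](O[Si](C)(C)C(C)(C)C)CC[C@]1(C)CC[C@@H]([C@@H](C)C(=O)O)OO1 | intermediate
22 | (2R)-2-[(3S,6R)-6-[(3R)-3-hydroxy-4-methylidene-6-(2,6,6-trimethylcyclohex-1-en-1-yl)hexyl]-6-methyl-1,2-dioxan-3-yl]propanoic acid | C=C(CCC1=C(C)CCCC1(C)C)[C@H](O)CC[C@]1(C)CC[C@@H]([C@@H](C)C(=O)O)OO1 | target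

## Step count and risks

Total steps: 13. Longest linear sequence: 12 steps (steps 1, 2 and 4–13, from 1).

The three steps most likely to fail:

**Step 11 (the proposed new step).** Superoxide may attack the acyl carbon instead (giving the β-hydroxy acid with retention), the peroxide anion may add to a second lactone, or the peroxyl radical may close a dioxolane onto the alkene. The fallback uses known chemistry, sets out from 18 and comes back at 21. LiBH4 (THF, 0 °C) reduces 18 to the anti 1,3-diol F1. PivCl and pyridine at −20 °C give the primary pivalate F2, and MsCl with Et3N gives the secondary mesylate F3. KOH and 50% H2O2 in MeOH–THF displace the mesylate with inversion to give the secondary hydroperoxide F4. Hg(OAc)2 then NaBH4, as in step 12, give the dioxane pivalate F5. i-Bu2AlH at −78 °C frees the dioxane propanol F6. TEMPO and PhI(OAc)2 in MeCN–H2O oxidise it to acid 21, and step 13 follows.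

**Step 12.** Divalent mercury may add to the other alkenes, the free acid may lactonise, or the 5-exo dioxolane may form. The fallback sets out from 19 and comes back at 21. TMSCHN2 (MeOH–toluene, 0 °C) gives the methyl ester F7, which removes the competing carboxyl nucleophile. N-Iodosuccinimide in CH2Cl2 at 0 °C in the dark closes the ring through the iodonium ion to the iodo-dioxane ester F8. Bu3SnH with Et3B/air at 0 °C removes iodine to give the dioxane methyl ester F9. LiOH in THF–H2O gives 21.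

**Step 9.** The carbonylation catalyst is sensitive and the silyl ether or alkenes may interfere. The fallback sets out from 11 and comes back at 18, replacing steps 8–10. Carboalumination and ate formation as in step 8, followed by bought ethyl (S)-3,4-epoxybutanoate in place of 12, give the β-hydroxy ester F10. Fráter–Seebach alkylation (LiN(i-Pr)2 2.2 equiv, then MeI) gives the anti α-methyl β-hydroxy ester F11. LiOH gives the β-hydroxy acid F12. PhSO2Cl in pyridine at 0 °C (carboxyl activation, retention at the carbinol) closes β-lactone 18.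

## Further compounds

F1 | step 11 | (2S,3R,5E,9R)-9-(tert-butyldimethylsilyloxy)-2,6-dimethyl-10-methylidene-12-(2,6,6-trimethylcyclohex-1-en-1-yl)dodec-5-ene-1,3-diol | C=C(CCC1=C(C)CCCC1(C)C)[C@H](O[Si](C)(C)C(C)(C)C)CC/C(C)=C/C[C@@H](O)[C@@H](C)CO
F2 | step 11 | (2S,3R,5E,9R)-9-(tert-butyldimethylsilyloxy)-3-hydroxy-2,6-dimethyl-10-methylidene-12-(2,6,6-trimethylcyclohex-1-en-1-yl)dodec-5-en-1-yl 2,2-dimethylpropanoate | C=C(CCC1=C(C)CCCC1(C)C)[C@H](O[Si](C)(C)C(C)(C)C)CC/C(C)=C/C[C@@H](O)[C@@H](C)COC(=O)C(C)(C)C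
F3 | step 11 | (2S,3R,5E,9R)-9-(tert-butyldimethylsilyloxy)-3-(methanesulfonyloxy)-2,6-dimethyl-10-methylidene-12-(2,6,6-trimethylcyclohex-1-en-1-yl)dodec-5-en-1-yl 2,2-dimethylpropanoate | C=C(CCC1=C(C)CCCC1(C)C)[C@H](O[Si](C)(C)C(C)(C)C)CC/C(C)=C/C[C@@H](OS(C)(=O)=O)[C@@H](C)COC(=O)C(C)(C)C
F4 | step 11 | (2S,3S,5E,9R)-9-(tert-butyldimethylsilyloxy)-3-hydroperoxy-2,6-dimethyl-10-methylidene-12-(2,6,6-trimethylcyclohex-1-en-1-yl)dodec-5-en-1-yl 2,2-dimethylpropanoate | C=C(CCC1=C(C)CCCC1(C)C)[C@H](O[Si](C)(C)C(C)(C)C)CC/C(C)=C/C[C@H](OO)[C@@H](C)COC(=O)C(C)(C)C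
F5 | step 11 | (2S)-2-[(3S,6S)-6-[(3R)-3-(tert-butyldimethylsilyloxy)-4-methylidene-6-(2,6,6-trimethylcyclohex-1-en-1-yl)hexyl]-6-methyl-1,2-dioxan-3-yl]propyl 2,2-dimethylpropanoate | C=C(CCC1=C(C)CCCC1(C)C)[C@H](O[Si](C)(C)C(C)(C)C)CC[C@]1(C)CC[C@@H]([C@@H](C)COC(=O)C(C)(C)C)OO1
F6 | step 11 | (2S)-2-[(3S,6S)-6-[(3R)-3-(tert-butyldimethylsilyloxy)-4-methylidene-6-(2,6,6-trimethylcyclohex-1-en-1-yl)hexyl]-6-methyl-1,2-dioxan-3-yl]propan-1-ol | C=C(CCC1=C(C)CCCC1(C)C)[C@H](O[Si](C)(C)C(C)(C)C)CC[C@]1(C)CC[C@@H]([C@@H](C)CO)OO1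
F7 | step 12 | methyl (2R,3S,5E,9R)-9-(tert-butyldimethylsilyloxy)-3-hydroperoxy-2,6-dimethyl-10-methylidene-12-(2,6,6-trimethylcyclohex-1-en-1-yl)dodec-5-enoate | C=C(CCC1=C(C)CCCC1(C)C)[C@H](O[Si](C)(C)C(C)(C)C)CC/C(C)=C/C[C@H](OO)[C@@H](C)C(=O)OC
F8 | step 12 | methyl (2R)-2-[(3S,5S,6R)-6-[(3R)-3-(tert-butyldimethylsilyloxy)-4-methylidene-6-(2,6,6-trimethylcyclohex-1-en-1-yl)hexyl]-5-iodo-6-methyl-1,2-dioxan-3-yl]propanoate | C=C(CCC1=C(C)CCCC1(C)C)[C@H](O[Si](C)(C)C(C)(C)C)CC[C@]1(C)[C@@H](I)C[C@@H]([C@@H](C)C(=O)OC)OO1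
F9 | step 12 | methyl (2R)-2-[(3S,6S)-6-[(3R)-3-(tert-butyldimethylsilyloxy)-4-methylidene-6-(2,6,6-trimethylcyclohex-1-en-1-yl)hexyl]-6-methyl-1,2-dioxan-3-yl]propanoate | C=C(CCC1=C(C)CCCC1(C)C)[C@H](O[Si](C)(C)C(C)(C)C)CC[C@]1(C)CC[C@@H]([C@@H](C)C(=O)OC)OO1
F10 | step 9 | ethyl (3R,5E,9R)-9-(tert-butyldimethylsilyloxy)-3-hydroxy-6-methyl-10-methylidene-12-(2,6,6-trimethylcyclohex-1-en-1-yl)dodec-5-enoate | C=C(CCC1=C(C)CCCC1(C)C)[C@H](O[Si](C)(C)C(C)(C)C)CC/C(C)=C/C[C@@H](O)CC(=O)OCC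
F11 | step 9 | ethyl (2R,3R,5E,9R)-9-(tert-butyldimethylsilyloxy)-3-hydroxy-2,6-dimethyl-10-methylidene-12-(2,6,6-trimethylcyclohex-1-en-1-yl)dodec-5-enoate | C=C(CCC1=C(C)CCCC1(C)C)[C@H](O[Si](C)(C)C(C)(C)C)CC/C(C)=C/C[C@@H](O)[C@@H](C)C(=O)OCC
F12 | step 9 | (2R,3R,5E,9R)-9-(tert-butyldimethylsilyloxy)-3-hydroxy-2,6-dimethyl-10-methylidene-12-(2,6,6-trimethylcyclohex-1-en-1-yl)dodec-5-enoic acid | C=C(CCC1=C(C)CCCC1(C)C)[C@H](O[Si](C)(C)C(C)(C)C)CC/C(C)=C/C[C@@H](O)[C@@H](C)C(=O)O
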